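Ring B is built on the diaryl ether oxygen instead of being coupled to ring A. Ring B carries oxygen on C4' and C6' (a resorcinol pattern), with the ether oxygen on C1' and the hydroxymethyl carbon on C2'; this pattern is what the key step exploits. An aryloxyacetone supplies C5', C6' and C1', and a 4-silyloxybut-2-ynoate supplies C2'–C4' with the CH2O branch. In one operation a Michael addition (C1'–C2') and a Claisen acylation (C4'–C5') close ring B and aromatise it to the resorcinol. The precursor is the acetonyl ether of mono-prenylated 2-iodo-orcinol; iodine marks the site of the ring A ester.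

Key step: step 5

Remark: the target has no stereocentre and no stereogenic double bond, so it is one achiral compound and no step has to set configuration. Atom labels: ring A C1 (CO2Me), C2 (O-prenyl), C4 (CH3), C6 (ether O); ring B C1' (ether O), C2' (CH2OH), C4' and C6' (OMe).

Step 1
Reactants: 1 orcinol (5-methylbenzene-1,3-diol)
Product: 2 2-iodo-5-methylbenzene-1,3-diol
Conditions: I2 (1.05 equiv), NaHCO3 (1.1 equiv), THF/H2O 1:1, 0 °C to rt
Reagents that add atoms: iodine, II
Why: Electrophilic aromatic iodination of the resorcinol mono-phenoxide in aqueous bicarbonate goes to the carbon flanked by both hydroxyls, as it does for resorcinol itself, and a single equivalent of iodine limits over-iodination.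

Step 2
Reactants: 2 2-iodo-5-methylbenzene-1,3-diol (2 equiv); 3 prenyl bromide (1-bromo-3-methylbut-2-ene, 1 equiv)
Product: 4 2-iodo-5-methyl-3-[(3-methylbut-2-en-1-yl)oxy]phenol
Conditions: K2CO3 (1.0 equiv), acetone, rt; surplus 2 recovered on chromatography
Reagents that add atoms: none
Why: Williamson O-alkylation with a reactive allylic bromide and carbonate in acetone favours O- over C-alkylation, and working with the symmetric diol in excess suppresses the bis-ether while the surplus diol is recovered.

Step 3
Reactants: 4 2-iodo-5-methyl-3-[(3-methylbut-2-en-1-yl)oxy]phenol; 5 chloroacetone (1-chloropropan-2-one)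
Product: 6 1-{2-iodo-5-methyl-3-[(3-methylbut-2-en-1-yl)oxy]phenoxy}propan-2-one
Conditions: K2CO3 (1.5 equiv), KI (10 mol %), acetone, 50 °C
Reagents that add atoms: none
Why: Williamson etherification of the remaining phenol with an α-chloro ketone, accelerated by in situ Finkelstein exchange, under a carbonate base too weak to enolise the product appreciably or to touch the prenyl ether and the aryl iodide.

Step 4
Reactants: 7 tert-butyldimethyl(prop-2-yn-1-yloxy)silane (commercial silyl ether of propargyl alcohol)
Product: 9 methyl 4-[(tert-butyldimethylsilyl)oxy]but-2-ynoate, via lithium acetylide 8 (not isolated)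
Conditions: n-BuLi (1.05 equiv), THF, −78 °C; ClCO2Me (1.2 equiv), −78 to 0 °C
Reagents that add atoms: methyl chloroformate, COC(=O)Cl
Why: Deprotonation of the terminal alkyne and C-acylation of the lithium acetylide with a chloroformate is the standard entry to 2-ynoates, and the silyl ether is inert to n-BuLi at −78 °C.

Step 5
Reactants: 6 1-{2-iodo-5-methyl-3-[(3-methylbut-2-en-1-yl)oxy]phenoxy}propan-2-one; 9 methyl 4-[(tert-butyldimethylsilyl)oxy]but-2-ynoate
Product: 13 4-{2-iodo-5-methyl-3-[(3-methylbut-2-en-1-yl)oxy]phenoxy}-5-{[(tert-butyldimethylsilyl)oxy]methyl}benzene-1,3-diol, via sodium Z-enolate 10 (not isolated), via Michael adduct 11 (not isolated), via cyclohexenedione 12 (not isolated)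
Conditions: NaOt-Bu (0.95 equiv), THF, −40 °C; 9 (1.1 equiv), −40 to 0 °C; NaOt-Bu (1.5 equiv), 0 °C to rt; AcOH quench
Reagents that add atoms: none
Why: Sub-stoichiometric NaOt-Bu deprotonates 6 under proton-exchange equilibrium to the more stable enolate on the aryloxy-bearing carbon (Z, sodium chelated between the enolate and aryl ether oxygens), which adds to the ynoate β-carbon (the one carrying CH2OTBS) to form C1'–C2'; the allenolate is protonated by t-BuOH and adduct 11 then sits as an extended dienolate through which its E/Z geometry equilibrates. With more base the methyl-side enolate of the Z isomer attacks the ester carbonyl in a 6-exo-trig Claisen closure that forms C4'–C5' and expels methoxide, and the resulting cyclohex-5-ene-1,3-dione 12 is the keto tautomer of the resorcinol, so it aromatises at once and is held as the phenoxide, which makes the sequence irreversible. The closest known reaction type is the Michael–Claisen [3+3] cycloaromatisation of ketones that are nucleophilic at both α-carbons with alkynoates, together with the related cyclohexane-1,3-dione synthesis from substituted acetones and enoates. No stereocentre survives: the transient C1' centre and the enoate geometry are erased by enolisation and aromatisation. The step needs the aryloxy carbon and not CH3 to be the Michael donor, and C- rather than O-acylation in the closure; the first is secured by the roughly three pK units by which the aryloxy group acidifies its own carbon and by forming the enolate before the ynoate is added, the second by the reversibility of pyranone formation under alkoxide against irreversible aromatisation. Ring A offers the carbanion no electrophile because iodine stands where the ester will be, both ring A oxygens are alkylated so no phenol drains base, and the CH2OTBS group ends up meta to both phenoxides so that it cannot be expelled.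

Step 6
Reactants: 13 4-{2-iodo-5-methyl-3-[(3-methylbut-2-en-1-yl)oxy]phenoxy}-5-{[(tert-butyldimethylsilyl)oxy]methyl}benzene-1,3-diol
Product: 14 tert-butyl[(2-{2-iodo-5-methyl-3-[(3-methylbut-2-en-1-yl)oxy]phenoxy}-3,5-dimethoxybenzyl)oxy]dimethylsilane
Conditions: MeI (4 equiv), K2CO3 (3 equiv), acetone, 40 °C
Reagents that add atoms: iodomethane, CI
Why: Williamson O-methylation of both phenols with excess iodomethane and carbonate, conditions under which the alkyl silyl ether, the prenyl ether and the aryl iodide are stable; it also removes the acidic protons that would quench the organometallic of the next step.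

Step 7
Reactants: 14 tert-butyl[(2-{2-iodo-5-methyl-3-[(3-methylbut-2-en-1-yl)oxy]phenoxy}-3,5-dimethoxybenzyl)oxy]dimethylsilane
Product: 16 methyl 2-[2-({[tert-butyl(dimethyl)silyl]oxy}methyl)-4,6-dimethoxyphenoxy]-4-methyl-6-[(3-methylbut-2-en-1-yl)oxy]benzoate, via arylmagnesium chloride 15 (not isolated)
Conditions: i-PrMgCl·LiCl (1.2 equiv), THF, −20 to 0 °C; then added to ClCO2Me (3 equiv), THF, −40 °C to rt
Reagents that add atoms: methyl chloroformate, COC(=O)Cl
Why: Iodine–magnesium exchange with the LiCl-activated Grignard reagent is favoured at an aryl iodide flanked by two ether oxygens and tolerates ethers and silyl ethers, and inverse addition of the arylmagnesium to excess chloroformate stops at the ester because a 2,6-disubstituted benzoate resists a second addition.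

Step 8
Reactants: 16 methyl 2-[2-({[tert-butyl(dimethyl)silyl]oxy}methyl)-4,6-dimethoxyphenoxy]-4-methyl-6-[(3-methylbut-2-en-1-yl)oxy]benzoate
Product: 17 methyl 2-[2-(hydroxymethyl)-4,6-dimethoxyphenoxy]-4-methyl-6-[(3-methylbut-2-en-1-yl)oxy]benzoate (CNP0573678.0)
Conditions: TBAF (1.5 equiv), AcOH (1.5 equiv), THF, 0 °C to rt
Reagents that add atoms: none
Why: Fluoride cleaves the primary silyl ether by attack at silicon, and the acetic acid buffer keeps the released alkoxide protonated so that it cannot transesterify onto the ring A ester, while the acid-labile prenyl ether is not exposed to strong acid.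

Compound list
1 | orcinol (5-methylbenzene-1,3-diol) | Cc1cc(O)cc(O)c1 | starting material
2 | 2-iodo-5-methylbenzene-1,3-diol | Cc1cc(O)c(I)c(O)c1 | intermediate
3 | prenyl bromide (1-bromo-3-methylbut-2-ene) | CC(C)=CCBr | starting material
4 | 2-iodo-5-methyl-3-[(3-methylbut-2-en-1-yl)oxy]phenol | Cc1cc(O)c(I)c(OCC=C(C)C)c1 | intermediate
5 | chloroacetone (1-chloropropan-2-one) | CC(=O)CCl | starting material
6 | 1-{2-iodo-5-methyl-3-[(3-methylbut-2-en-1-yl)oxy]phenoxy}propan-2-one | CC(=O)COc1cc(C)cc(OCC=C(C)C)c1I | intermediate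
7 | tert-butyldimethyl(prop-2-yn-1-yloxy)silane | C#CCO[Si](C)(C)C(C)(C)C | starting material
8 | lithium acetylide of 7, {3-[(tert-butyldimethylsilyl)oxy]prop-1-yn-1-yl}lithium (not isolated) | [Li]C#CCO[Si](C)(C)C(C)(C)C | intermediate
9 | methyl 4-[(tert-butyldimethylsilyl)oxy]but-2-ynoate | COC(=O)C#CCO[Si](C)(C)C(C)(C)C | intermediate
10 | sodium (Z)-1-{2-iodo-5-methyl-3-[(3-methylbut-2-en-1-yl)oxy]phenoxy}prop-1-en-2-olate (not isolated) | C/C([O-])=C/Oc1cc(C)cc(OCC=C(C)C)c1I.[Na+] | intermediate
11 | methyl (2Z)-3-({[tert-butyl(dimethyl)silyl]oxy}methyl)-4-{2-iodo-5-methyl-3-[(3-methylbut-2-en-1-yl)oxy]phenoxy}-5-oxohex-2-enoate (racemic at C4; present as its sodium dienolate; not isolated) | COC(=O)/C=C(/CO[Si](C)(C)C(C)(C)C)C(Oc1cc(C)cc(OCC=C(C)C)c1I)C(C)=O | intermediate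
12 | 4-{2-iodo-5-methyl-3-[(3-methylbut-2-en-1-yl)oxy]phenoxy}-5-({[tert-butyl(dimethyl)silyl]oxy}methyl)cyclohex-5-ene-1,3-dione (racemic keto tautomer of 13; not isolated) | O=C1CC(=O)C(Oc2cc(C)cc(OCC=C(C)C)c2I)C(CO[Si](C)(C)C(C)(C)C)=C1 | intermediate
13 | 4-{2-iodo-5-methyl-3-[(3-methylbut-2-en-1-yl)oxy]phenoxy}-5-{[(tert-butyldimethylsilyl)oxy]methyl}benzene-1,3-diol | Oc1cc(O)c(Oc2cc(C)cc(OCC=C(C)C)c2I)c(CO[Si](C)(C)C(C)(C)C)c1 | intermediate
14 | tert-butyl[(2-{2-iodo-5-methyl-3-[(3-methylbut-2-en-1-yl)oxy]phenoxy}-3,5-dimethoxybenzyl)oxy]dimethylsilane | COc1cc(CO[Si](C)(C)C(C)(C)C)c(Oc2cc(C)cc(OCC=C(C)C)c2I)c(OC)c1 | intermediate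
15 | {2-[2-({[tert-butyl(dimethyl)silyl]oxy}methyl)-4,6-dimethoxyphenoxy]-4-methyl-6-[(3-methylbut-2-en-1-yl)oxy]phenyl}magnesium chloride, LiCl complex (not isolated) | COc1cc(CO[Si](C)(C)C(C)(C)C)c(Oc2cc(C)cc(OCC=C(C)C)c2[Mg]Cl)c(OC)c1 | intermediate
16 | methyl 2-[2-({[tert-butyl(dimethyl)silyl]oxy}methyl)-4,6-dimethoxyphenoxy]-4-methyl-6-[(3-methylbut-2-en-1-yl)oxy]benzoate | COC(=O)c1c(OCC=C(C)C)cc(C)cc1Oc1c(CO[Si](C)(C)C(C)(C)C)cc(OC)cc1OC | intermediate
17 | methyl 2-[2-(hydroxymethyl)-4,6-dimethoxyphenoxy]-4-methyl-6-[(3-methylbut-2-en-1-yl)oxy]benzoate (achiral) | COC(=O)c1c(OCC=C(C)C)cc(C)cc1Oc1c(CO)cc(OC)cc1OC | target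

Total step count: 8
Longest linear sequence: 7 steps (1 → 2 → 4 → 6 → 13 → 14 → 16 → 17; the ynoate 9 is made in one side step)

Steps most likely to fail

Step 5. Several things may go wrong. The conjugate addition may run through the methyl-side enolate and lead to the 2-aryloxy regioisomer. The adduct may close through oxygen to a 2-pyranone that does not revert. The ynoate may isomerise under base before it is intercepted. The fallback sets out from 4 and returns at 14; it forms the diaryl ether bond and gives up the ring construction. Commercial (3,5-dimethoxyphenyl)methanol F1 is brominated with NBS (MeCN, 0 °C) at the position ortho to the CH2OH group and para to a methoxy group to give (2-bromo-3,5-dimethoxyphenyl)methanol F2. TBSCl and imidazole in DMF give [(2-bromo-3,5-dimethoxybenzyl)oxy](tert-butyl)dimethylsilane F3. Bromine–lithium exchange (n-BuLi, THF, −78 °C) gives [2-({[tert-butyl(dimethyl)silyl]oxy}methyl)-4,6-dimethoxyphenyl]lithium F4, which is trapped with B(Oi-Pr)3 and hydrolysed with aqueous NH4Cl to [2-({[tert-butyl(dimethyl)silyl]oxy}methyl)-4,6-dimethoxyphenyl]boronic acid F5. Chan–Lam coupling of F5 with phenol 4 (Cu(OAc)2, pyridine, 4 Å MS, CH2Cl2, air, rt) should leave the aryl iodide untouched and give 14 directly, with both methyl ethers already in place.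

Step 7. The iodine–magnesium exchange may stay incomplete at the electron-rich, doubly ortho-substituted carbon, or the arylmagnesium may be protonated before the slow acylation, which would return the deiodinated arene. The fallback runs from 14 to 16 and replaces direct acylation by carboxylation followed by O-alkylation. t-BuLi (2 equiv, Et2O, −78 °C) should give {2-[2-({[tert-butyl(dimethyl)silyl]oxy}methyl)-4,6-dimethoxyphenoxy]-4-methyl-6-[(3-methylbut-2-en-1-yl)oxy]phenyl}lithium F6. CO2 converts it to lithium 2-[2-({[tert-butyl(dimethyl)silyl]oxy}methyl)-4,6-dimethoxyphenoxy]-4-methyl-6-[(3-methylbut-2-en-1-yl)oxy]benzoate F7. MeI in DMF at rt then alkylates the carboxylate oxygen, which lies away from the two ortho substituents, to give 16.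

Step 2. Over-alkylation to the bis-ether and some C-prenylation may leave little mono-ether. The fallback runs from 2 to 4. Exhaustive prenylation with excess 3 (K2CO3, DMF, rt) gives 2-iodo-5-methyl-1,3-bis[(3-methylbut-2-en-1-yl)oxy]benzene F8. One ether is then cleaved by SN2 attack of sodium ethanethiolate on a prenyl CH2 (DMF, 60 °C, dark). The phenoxide that forms makes the second aryloxide a far poorer leaving group, so the cleavage should stop at 4.

Further compounds
F1 | step 5 | (3,5-dimethoxyphenyl)methanol | COc1cc(CO)cc(OC)c1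
F2 | step 5 | (2-bromo-3,5-dimethoxyphenyl)methanol | OCc1cc(OC)cc(OC)c1Br
F3 | step 5 | [(2-bromo-3,5-dimethoxybenzyl)oxy](tert-butyl)dimethylsilane | CC(C)(C)[Si](C)(C)OCc1cc(OC)cc(OC)c1Br
F4 | step 5 | [2-({[tert-butyl(dimethyl)silyl]oxy}methyl)-4,6-dimethoxyphenyl]lithium | CC(C)(C)[Si](C)(C)OCc1cc(OC)cc(OC)c1[Li]
F5 | step 5 | [2-({[tert-butyl(dimethyl)silyl]oxy}methyl)-4,6-dimethoxyphenyl]boronic acid | CC(C)(C)[Si](C)(C)OCc1cc(OC)cc(OC)c1B(O)O
F6 | step 7 | {2-[2-({[tert-butyl(dimethyl)silyl]oxy}methyl)-4,6-dimethoxyphenoxy]-4-methyl-6-[(3-methylbut-2-en-1-yl)oxy]phenyl}lithium | COc1cc(CO[Si](C)(C)C(C)(C)C)c(Oc2cc(C)cc(OCC=C(C)C)c2[Li])c(OC)c1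
F7 | step 7 | lithium 2-[2-({[tert-butyl(dimethyl)silyl]oxy}methyl)-4,6-dimethoxyphenoxy]-4-methyl-6-[(3-methylbut-2-en-1-yl)oxy]benzoate | [Li+].[O-]C(=O)c1c(OCC=C(C)C)cc(C)cc1Oc1c(CO[Si](C)(C)C(C)(C)C)cc(OC)cc1OC
F8 | step 2 | 2-iodo-5-methyl-1,3-bis[(3-methylbut-2-en-1-yl)oxy]benzene | Cc1cc(OCC=C(C)C)c(I)c(OCC=C(C)C)c1
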